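**Remarks on the chemistry (assumptions, one line each)**

- The target is numbered as an azulene: C1 (CH2), C2 (methyl, oxirane), C3 (oxirane CH), C3a, C4, C5 (carbinol), C6, C7 (ester), C8 (isopropyl), C8a; ring A is the five-membered ring, ring B the seven-membered ring. PMB = 4-methoxybenzyl, TBS = tert-butyldimethylsilyl, TES = triethylsilyl.
- The ketone formed in the rearrangement is β,γ-unsaturated; with lowest locants it is a cyclohept-3-en-1-one and is named so here.
- Assumption: the side-arm methyl ketone is carried as its (S)-configured PMB-protected carbinol instead of a ketal. This avoids a β,γ-unsaturated ketone on the way to the precursor, makes the wrong cyclopropane antipode a separable diastereomer, and leaves the carbon skeletons of precursor 16 and product 19 unchanged.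
- O-5 and O-7 are trans on ring B, so a 5,7-acetonide would be an inside–outside bridged bicycle; where both oxygens need masking, two separate silyl ethers are drawn.
- Assumption: 1 and 26 are catalogue compounds. The TADDOL ligand in step 8 is used as whichever enantiomer the sense of induction calls for.

## Structural features

The target is a trans-fused hydroazulene: ring A (C1, C2, C3, C3a, C8a) is a cyclopentane with a trisubstituted oxirane across C2–C3 (methyl on C2), and ring B (C3a, C4 to C8, C8a) is a cycloheptane. There are seven stereocentres: the β-oxirane at C2/C3 (syn to H-8a), the trans ring fusion C3a/C8a, the tertiary carbinol C5 (hydroxyl β), the 4-hydroxybenzoate at C7 (α) and the isopropyl group at C8 (β). C3, C3a, C8a, C8 and C7 form an unbroken chain of five stereocentres; the two ring B oxygens are 1,3-anti, and the isopropyl group is trans to the C7 oxygen and to the C8a–C1 bond. The fragile groups are the oxirane (acid), the aryl ester (base, nucleophiles), the phenol, and any β-hydroxy ketone formed from C5–OH and a C7 carbonyl (retro-aldol, dehydration). The real difficulty is not ring A but relative and absolute control on a mobile seven-membered ring, including a tertiary centre that cannot be corrected by epimerisation. The key step uses the fact that in ring B the fusion bond C3a–C8a lies opposite the C5–C6–C7 segment: a temporary C5–C7 bond turns that segment into a cyclopropanol flanked by the alkenes C4=C3a and C8=C8a, and a (3,3) shift then forms C3a–C8a, breaks C5–C7, and leaves a carbonyl at C5 and an alkene at C7=C8.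

## Logic of the disconnections

The two C–O bonds of the oxirane in 34 are cut first, giving 33. The oxirane is the most acid-labile group and is best made last; the forward step must find the β face of a trans-fused cyclopentene without a directing group in reach.

The two O–Si bonds are restored in going back to 32. Phenol and tertiary hydroxyl have to be masked during the basic and oxidative steps of ring A construction; the forward step needs a fluoride source that spares the aryl ester.

The C2=C3 double bond of 32 is cut to the diene 31. This removes ring A and leaves a monocyclic problem; the forward metathesis needs the two alkenyl arms on adjacent trans carbons, which the key step provides.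

The two terminal C=C bonds of 31 go back to the carbonyls of 30, these to the alcohols of 29 and to the two PMB ethers of 28. One deprotection and one oxidation serve both arms; the forward olefination must not epimerise the α-branched aldehyde or attack the ester.

The ester C–O bond and the tertiary O–Si bond of 28 are cut to 25 and 26. Acylating at this point lets the ester protect O-7, so no separate group is needed there; the forward step must distinguish the secondary from the tertiary hydroxyl.

The C7–H bond of 25 is cut to ketone 24. This puts the C7 configuration under the control of the C5 hydroxyl; the forward reduction must be an internal hydride delivery.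

The C8 configuration and the C7 carbonyl of 24 are traced through 22 to the alkene of 20 (C7–O and C8–H bonds). The alkene is what the key step leaves behind; the forward sequence must correct the kinetic hydroboration outcome by equilibration next to the ketone.

The C5–CH3 bond of 20 is cut to ketone 19. The demand is attack on the carbonyl face anti to the C3a arm, with suppression of enolisation.

Key disconnection: in 19 the C3a–C8a bond is cut while the C5–C7 bond is formed in the retrosynthetic sense, giving 16. Ring B and both ring-fusion centres are traded for one cyclopropane and two alkene geometries; the forward step needs the cis arrangement of the alkenyl groups and a concerted pathway.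

The cyclopropane bonds C5–C6 and C5–C7 of 16 are cut to ester 14 and the organomagnesium 15 (from 9). The precursor falls into two fragments of similar size; the forward step must give the cis diastereomer and a useful enantiomeric bias.

Bromide 9 goes back through 8 and 7 to 6, and 6 is cut at the vinyl–isopropyl bond and at the vinyl–CH2 bond to 1, 2 and 3. One operation sets the trisubstituted alkene geometry; the forward step needs syn addition and retention on trapping.

Ester 14 goes back through alkyne 13 (cut at the alkyne–carboxyl bond via 12) to 11 and 10. The Z geometry comes from semi-hydrogenation and not from an olefination that could leak the E isomer.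

## Other disconnections considered

Alternative 1: The cut is the C2=C3 bond of ring A in a hydroazulene A2 whose ring B is complete, going back to the trans keto-aldehyde A1. The forward key step is a reductive carbonyl coupling with TiCl3/Zn–Cu (low-valent titanium) in refluxing dimethoxyethane.
- In favour: it forms the trisubstituted alkene directly from the two carbonyls, adds no carbon that must later be expelled, and five-membered closure is the best case for this coupling.
- Against: A1 already contains ring B and all five of its stereocentres, so the cut is an endgame tactic and leaves the main problem untouched. The reagent is strongly reducing and oxophilic, so the aryl ester cannot be present. Both ring B oxygens need masking, and because they are trans this means two separate ethers, put on and taken off again.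
- Comparison, structure: equal. The chosen plan closes the same bond.
- Comparison, mechanism: the chosen plan closes it by metathesis, which tolerates the ester and a silyl ether.
- Comparison, step economy: the coupling is better by one step at the ring closure (named as such), but the extra protection and deprotection of O-7 should cancel the gain. It is kept as a reserve for steps 17 and 18.

Alternative 2: The cuts are C8–C8a and C3a–C4, the two bonds from the ring-fusion carbons into ring B, so ring A is bought as cyclopent-2-enone A3. In the forward key step the silyl ketene acetal A4 adds under a chiral oxazaborolidinium Lewis acid, and the regenerated enolate is alkylated with 3-iodo-2-methylprop-1-ene A5 to give keto ester A6.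
- In favour: the absolute configuration comes from a catalytic step on cheap materials at the outset. This is better than the chosen plan, whose enantio-determining step needs a stoichiometric chiral titanium alkoxide and a diastereomer separation as safeguard (named as such). The trans relation of C3a and C8a from anti alkylation is as dependable as the boat transition state of the chosen plan (equal).
- Against: no ring is formed. Ring B must still be closed between the ester carbon (future C7) and the alkene terminus (future C6), an entropically unfavourable seven-membered closure. C5 and C7 are then set on the new ring. The ring A ketone sits at C3, so the C2 methyl and the alkene position need further steps. The C8 centre, set from a prochiral ketene acetal, is α to an ester and open to epimerisation.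
- Comparison, structure: it has ring A from the start; the chosen plan has ring B and both fusion centres from one event.
- Comparison, mechanism: ionic and catalyst-controlled against pericyclic and substrate-controlled.
- Comparison, step economy: A6 is reached far sooner than 19, but the way from A6 to the target is expected to be longer, so the totals should be similar at best.

Alternative 3: The cuts are C3a–C8a, C1–C2 and C2–C3, going back to the acyclic 1,8-enyne A7. In the forward key step Co2(CO)8 (zerovalent cobalt) joins alkyne, alkene and carbon monoxide to give the bicyclic enone A8.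
- In favour: two rings in one step is better than the one ring of the chosen key step (named as such). The C2 carbonyl is a handle for the methyl group. C5, C7 and C8 can be set in an open chain by well-understood acyclic methods, which is equal to or better than setting them on the seven-membered ring.
- Against: this cyclisation is dependable for five- and six-membered second rings; a seven-membered ring from a 1,8-enyne usually needs a rigid tether. The usual device, a cyclic acetal over the 1,3-diol, is excluded because O-5 and O-7 are trans and the product would be inside–outside bridged, so A7 carries two separate ethers and no conformational bias. Only C8a is set, with uncertain induction from C8. C3a must be set later by reducing the C3=C3a enone, where trans fusion is not assured.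
- Comparison, structure: the chosen plan sets both fusion centres stereospecifically.
- Comparison, mechanism: a metal-mediated cyclocarbonylation against a thermal sigmatropic shift with a precedented substrate class.
- Comparison, step economy: comparable on paper, but the ring-forming step carries much higher risk.

Key step: step 9

## Route

Step 1
Reactants: 1 tert-butyl(but-3-yn-1-yloxy)dimethylsilane; 2 isopropylmagnesium chloride; 3 (S)-2-methyloxirane
Product: 6 (2S,4Z)-7-(TBSO)-5-(propan-2-yl)hept-4-en-2-ol, via isopropylcopper 4 (not isolated), via alkenylcopper 5 (not isolated)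
Conditions: 2, CuBr·SMe2, Et2O/Me2S, −45 °C; 1, −25 °C; LiC≡CBu, HMPA, −78 °C; 3, −78 → −20 °C; H2O
Reagents that add atoms: none
Why: Normant carbocupration: isopropylcopper adds syn across the terminal alkyne with copper on the terminal carbon, so isopropyl and copper are cis; the mixed alkynyl cuprate then opens the epoxide at its CH2 with retention of the alkene geometry, and the (S) centre is not touched.

Step 2
Reactants: 6
Product: 7 (3Z,6S)-1-(TBSO)-6-(PMBO)-3-(propan-2-yl)hept-3-ene
Conditions: NaH, PMBCl, Bu4NI (cat.), THF/DMF, 0 → 20 °C
Reagents that add atoms: 4-methoxybenzyl chloride, COc1ccc(CCl)cc1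
Why: Williamson etherification of the secondary alkoxide; the silyl ether is too remote to migrate.

Step 3
Reactants: 7
Product: 8 (3Z,6S)-6-(PMBO)-3-(propan-2-yl)hept-3-en-1-ol
Conditions: Bu4NF, THF, 0 → 20 °C
Reagents that add atoms: none
Why: Fluoride-induced desilylation; the PMB ether and the alkene are inert.

Step 4
Reactants: 8
Product: 9 (3Z,6S)-1-bromo-6-(PMBO)-3-(propan-2-yl)hept-3-ene
Conditions: CBr4, PPh3, 2,6-lutidine (buffer), CH2Cl2, 0 °C
Reagents that add atoms: tetrabromomethane, BrC(Br)(Br)Br
Why: Appel reaction of a primary alcohol under buffered conditions that spare the acid-sensitive PMB ether.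

Step 5
Reactants: 10 prop-2-yn-1-ol
Product: 11 1-methoxy-4-[(prop-2-yn-1-yloxy)methyl]benzene
Conditions: NaH, PMBCl, Bu4NI (cat.), THF, 0 → 20 °C
Reagents that add atoms: 4-methoxybenzyl chloride, COc1ccc(CCl)cc1
Why: Williamson etherification; the alkoxide is far more basic than the acetylide is accessible under these conditions.

Step 6
Reactants: 11
Product: 13 methyl 4-(PMBO)but-2-ynoate, via lithium acetylide 12 (not isolated)
Conditions: n-BuLi, THF, −78 °C; ClCO2Me, −78 → 0 °C
Reagents that add atoms: methyl chloroformate, COC(=O)Cl
Why: C-acylation of a lithium acetylide with a chloroformate, a standard route to alk-2-ynoates.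

Step 7
Reactants: 13
Product: 14 methyl (2Z)-4-(PMBO)but-2-enoate
Conditions: H2 (1 atm), Pd/CaCO3–Pb(OAc)2, quinoline, EtOAc, 20 °C
Reagents that add atoms: none
Why: Lindlar semi-hydrogenation: syn delivery of hydrogen on the poisoned palladium surface gives the Z enoate, and no basic or nucleophilic reagent is present that could isomerise it.

Step 8
Reactants: 9; 14
Product: 16 (1S,2S)-1-[(1Z)-3-(PMBO)prop-1-en-1-yl]-2-[(3E,6S)-6-(PMBO)-2-methylhept-3-en-3-yl]cyclopropan-1-ol, via Grignard reagent 15 (not isolated)
Conditions: 9, Mg, THF, 20 °C; then 14, Ti(OiPr)4 (1.0 equiv), TADDOL (1.0 equiv, using the enantiomer that gives 1S,2S), THF, 0 → 20 °C, 15 (2.4 equiv) added over 2 h; H2O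
Reagents that add atoms: none
Why: Kulinkovich hydroxycyclopropanation in its TADDOLate-mediated asymmetric form: the titanacyclopropane formed from two equivalents of 15 (one is lost as the alkane) inserts the ester carbonyl and the β-titanio ketone closes so that the two carbon substituents end cis. The chiral alkoxide should bias the absolute sense towards (1S,2S); because the side arm already holds an (S) centre, the unwanted cyclopropane antipode is a diastereomer and is removed by chromatography here or at 19.

Step 9
Reactants: 16
Product: 19 (5R,6S)-6-(PMBO-methyl)-5-[(2S)-2-(PMBO)propyl]-4-(propan-2-yl)cyclohept-3-en-1-one, via potassium cyclopropanolate 17 (not isolated), via potassium enolate 18 (not isolated)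
Conditions: KH, 18-crown-6, THF, −20 → 20 °C; pH 7 phosphate buffer, −78 °C
Reagents that add atoms: none
Why: Deprotonation gives 17, whose C1–C2 bond is weakened by the oxyanion; the two cis alkenyl groups fold over the three-membered ring in the only accessible (boat) geometry and a concerted (3,3) shift joins the alkene termini while C1–C2 breaks, giving enolate 18. The closest known reaction type is the anionic oxy-Cope form of the cis-divinylcyclopropane to cyclohepta-1,4-diene rearrangement, established for cis-1,2-dialkenylcyclopropanols. Ring B closes as a sigmatropic ring expansion (the three cyclopropane carbons plus two carbons from each alkene), suprafacial on both allyl units, so no Baldwin-type constraint applies. C6 of 19 (later C3a) is set by the Z alkene, which carries CH2OPMB inside the boat, and C5 (later C8a) by the E trisubstituted alkene, which carries its chain outside; one inside and one outside substituent end trans. The absolute configuration is relayed from C2 of the cyclopropane, because bonding occurs only on the alkene faces turned towards the ring. The step needs the concerted path to outrun heterolytic ring opening, which the cis arrangement from step 8 and the oxyanion acceleration should secure despite the inward substituent. Enolate 18 is regiodefined (C1=C7, away from the C3=C4 alkene), and cold neutral protonation should return the β,γ-unsaturated ketone without conjugation.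

Step 10
Reactants: 19
Product: 20 (1S,5R,6S)-6-(PMBO-methyl)-5-[(2S)-2-(PMBO)propyl]-1-methyl-4-(propan-2-yl)cyclohept-3-en-1-ol
Conditions: CeCl3, MeLi, THF, −78 °C; 19, −78 °C; H2O
Reagents that add atoms: methyllithium, [Li]C
Why: Organocerium (Imamoto) 1,2-addition, chosen because the methylene between carbonyl and alkene is easily enolised. Allylic 1,2-strain with the isopropyl group should hold the C5 arm pseudoaxial, so the trans C6 arm is axial on the other face and 1,3 to the carbonyl; methyl should enter anti to it, placing the hydroxyl cis to CH2OPMB.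

Step 11
Reactants: 20
Product: 22 (1R,3R,4R,5R,6S)-6-(PMBO-methyl)-5-[(2S)-2-(PMBO)propyl]-1-methyl-4-(propan-2-yl)cycloheptane-1,3-diol, via alkylborane 21 (not isolated)
Conditions: BH3·THF, THF, 0 → 20 °C; NaOH, H2O2, 0 → 20 °C
Reagents that add atoms: hydrogen peroxide, OO
Why: Brown hydroboration–oxidation: boron goes to the less substituted C3, and syn addition is expected on the face anti to the pseudoaxial C5 arm. The configurations created at C3 and C4 need not be correct, because both are reset in steps 12 and 13.

Step 12
Reactants: 22
Product: 24 (2S,3R,4S,6R)-6-hydroxy-4-(PMBO-methyl)-3-[(2S)-2-(PMBO)propyl]-6-methyl-2-(propan-2-yl)cycloheptan-1-one, via cis-ketone 23 (not isolated)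
Conditions: Dess–Martin periodinane, CH2Cl2, 0 → 20 °C; aq. NaHCO3/Na2S2O3 wash; DBU (0.3 equiv), CH2Cl2, 20 °C
Reagents that add atoms: none
Why: Dess–Martin oxidation leaves the tertiary alcohol alone. Amine-catalysed enolisation then moves the α-isopropyl centre to the thermodynamically favoured 2,3-trans arrangement, in which the three contiguous ring substituents alternate; the weak, non-nucleophilic base should keep alkoxide-driven retro-aldol cleavage in check.

Step 13
Reactants: 24
Product: 25 (1R,3S,4S,5R,6S)-6-(PMBO-methyl)-5-[(2S)-2-(PMBO)propyl]-1-methyl-4-(propan-2-yl)cycloheptane-1,3-diol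
Conditions: Me4NBH(OAc)3, MeCN/AcOH, −30 °C; aq. KNa tartrate
Reagents that add atoms: none
Why: Evans–Saksena reduction: the tertiary hydroxyl exchanges onto boron and hydride is delivered intramolecularly to the carbonyl face that the hydroxyl occupies, so the new hydroxyl ends 1,3-anti to it and trans to the isopropyl group.

Step 14
Reactants: 25; 26 4-(TBSO)benzoic acid
Product: 28 (1S,2S,3R,4S,6R)-4-(PMBO-methyl)-3-[(2S)-2-(PMBO)propyl]-6-methyl-2-(propan-2-yl)-6-(TESO)cycloheptyl 4-(TBSO)benzoate, via hydroxy ester 27 (not isolated)
Conditions: 26, DIC, DMAP, CH2Cl2, 20 °C; then 2,6-lutidine, TESOTf, 0 °C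
Reagents that add atoms: triethylsilyl trifluoromethanesulfonate, CC[Si](CC)(CC)OS(=O)(=O)C(F)(F)F
Why: Steglich esterification acylates only the secondary, menthol-like hydroxyl, and the ester then serves as the protecting group for O-7. The silyl triflate caps the tertiary hydroxyl so that the aldehyde of 30 cannot close to a lactol with it.

Step 15
Reactants: 28
Product: 29 (1S,2S,3R,4S,6R)-4-(hydroxymethyl)-3-[(2S)-2-hydroxypropyl]-6-methyl-2-(propan-2-yl)-6-(TESO)cycloheptyl 4-(TBSO)benzoate
Conditions: DDQ, CH2Cl2/pH 7 buffer, 0 → 20 °C
Reagents that add atoms: none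
Why: Oxidative cleavage of both PMB ethers by benzylic hydride abstraction and hydrolysis; the silyl ethers and the electron-poor aryl ester are inert.

Step 16
Reactants: 29
Product: 30 (1S,2S,3S,4S,6R)-4-formyl-6-methyl-3-(2-oxopropyl)-2-(propan-2-yl)-6-(TESO)cycloheptyl 4-(TBSO)benzoate
Conditions: Dess–Martin periodinane, pyridine, CH2Cl2, 0 → 20 °C
Reagents that add atoms: none
Why: Dess–Martin oxidation converts the primary and the secondary alcohol in one operation under near-neutral conditions that should not epimerise the α-branched aldehyde; the auxiliary (S) carbinol centre disappears here.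

Step 17
Reactants: 30
Product: 31 (1S,2S,3R,4R,6R)-4-ethenyl-6-methyl-3-(2-methylprop-2-en-1-yl)-2-(propan-2-yl)-6-(TESO)cycloheptyl 4-(TBSO)benzoate
Conditions: Ph3PCH3Br, KN(SiMe3)2, THF, 0 °C; 30, −78 → 20 °C
Reagents that add atoms: methyltriphenylphosphonium bromide, C[P+](c1ccccc1)(c1ccccc1)c1ccccc1.[Br-]
Why: Wittig methylenation of both carbonyls with salt-free ylide; the aldehyde reacts at low temperature before enolisation can epimerise C4, and the hindered, electron-rich benzoate should survive.

Step 18
Reactants: 31
Product: 32 (3aS,5R,7S,8S,8aR)-2,5-dimethyl-8-(propan-2-yl)-5-(TESO)-1,3a,4,5,6,7,8,8a-octahydroazulen-7-yl 4-(TBSO)benzoate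
Conditions: (H2IMes)(PCy3)Cl2Ru=CHPh (second-generation Grubbs catalyst, 5 mol %), CH2Cl2, 40 °C
Reagents that add atoms: none
Why: Ring-closing metathesis of a vinyl and an isopropenyl group on adjacent trans carbons closes ring A as the trisubstituted cyclopentene, driven by loss of ethene; no stereocentre is touched.

Step 19
Reactants: 32
Product: 33 (3aS,5R,7S,8S,8aR)-5-hydroxy-2,5-dimethyl-8-(propan-2-yl)-1,3a,4,5,6,7,8,8a-octahydroazulen-7-yl 4-hydroxybenzoate
Conditions: Bu4NF, THF, 0 → 20 °C; H2O
Reagents that add atoms: none
Why: Fluoride cleaves the aryl silyl ether at once and the tertiary triethylsilyl ether more slowly. Desilylation is placed before epoxidation so that neither fluoride nor acid meets the oxirane and the β face of ring A is free of the silyl group.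

Step 20
Reactants: 33
Product: 34 (2R,3S,3aS,5R,7S,8S,8aR)-2,3-epoxy-5-hydroxy-2,5-dimethyl-8-(propan-2-yl)decahydroazulen-7-yl 4-hydroxybenzoate
Conditions: mCPBA, CH2Cl2, −10 → 0 °C; aq. NaHCO3 wash
Reagents that add atoms: 3-chloroperoxybenzoic acid, OOC(=O)c1cccc(Cl)c1
Why: Prilezhaev epoxidation of the only alkene. In the trans-fused cyclopentene C8a is the envelope flap turned to the β face and both pseudoaxial allylic hydrogens (H-3a and one H-1) point α, so β attack is staggered and less encumbered and should give the 2β,3β-oxirane syn to H-8a; no directing group secures this face preference.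

## Compound list

1 | tert-butyl(but-3-yn-1-yloxy)dimethylsilane | C#CCCO[Si](C)(C)C(C)(C)C | starting material
2 | isopropylmagnesium chloride | CC(C)[Mg]Cl | starting material
3 | (S)-2-methyloxirane | C[C@H]1CO1 | starting material
4 | isopropylcopper (as its Me2S/MgBrCl complex) | CC(C)[Cu] | intermediate
5 | [(1Z)-4-(TBSO)-2-(propan-2-yl)but-1-en-1-yl]copper | [Cu]/C=C(\C(C)C)CCO[Si](C)(C)C(C)(C)C | intermediate
6 | (2S,4Z)-7-(TBSO)-5-(propan-2-yl)hept-4-en-2-ol | C[C@H](O)C/C=C(\C(C)C)CCO[Si](C)(C)C(C)(C)C | intermediate
7 | (3Z,6S)-1-(TBSO)-6-(PMBO)-3-(propan-2-yl)hept-3-ene | C[C@H](OCc1ccc(OC)cc1)C/C=C(\C(C)C)CCO[Si](C)(C)C(C)(C)C | intermediate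
8 | (3Z,6S)-6-(PMBO)-3-(propan-2-yl)hept-3-en-1-ol | C[C@H](OCc1ccc(OC)cc1)C/C=C(\C(C)C)CCO | intermediate
9 | (3Z,6S)-1-bromo-6-(PMBO)-3-(propan-2-yl)hept-3-ene | C[C@H](OCc1ccc(OC)cc1)C/C=C(\C(C)C)CCBr | intermediate
10 | prop-2-yn-1-ol | C#CCO | starting material
11 | 1-methoxy-4-[(prop-2-yn-1-yloxy)methyl]benzene | C#CCOCc1ccc(OC)cc1 | intermediate
12 | [3-(PMBO)prop-1-yn-1-yl]lithium | [Li]C#CCOCc1ccc(OC)cc1 | intermediate
13 | methyl 4-(PMBO)but-2-ynoate | COC(=O)C#CCOCc1ccc(OC)cc1 | intermediate
14 | methyl (2Z)-4-(PMBO)but-2-enoate | COC(=O)/C=C\COCc1ccc(OC)cc1 | intermediate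
15 | bromo[(3Z,6S)-6-(PMBO)-3-(propan-2-yl)hept-3-en-1-yl]magnesium | C[C@H](OCc1ccc(OC)cc1)C/C=C(\C(C)C)CC[Mg]Br | intermediate
16 | (1S,2S)-1-[(1Z)-3-(PMBO)prop-1-en-1-yl]-2-[(3E,6S)-6-(PMBO)-2-methylhept-3-en-3-yl]cyclopropan-1-ol | CC(C)/C(=C\C[C@H](C)OCc1ccc(OC)cc1)[C@@H]2C[C@]2(O)/C=C\COCc3ccc(OC)cc3 | intermediate
17 | potassium alkoxide of 16 (configuration as in 16) | CC(C)/C(=C\C[C@H](C)OCc1ccc(OC)cc1)[C@@H]2C[C@]2([O-])/C=C\COCc3ccc(OC)cc3.[K+] | intermediate
18 | potassium C1=C7 enolate of 19 (configuration as in 19) | CC(C)C1=CCC([O-])=C[C@H](COCc2ccc(OC)cc2)[C@H]1C[C@H](C)OCc3ccc(OC)cc3.[K+] | intermediate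
19 | (5R,6S)-6-(PMBO-methyl)-5-[(2S)-2-(PMBO)propyl]-4-(propan-2-yl)cyclohept-3-en-1-one | CC(C)C1=CCC(=O)C[C@H](COCc2ccc(OC)cc2)[C@H]1C[C@H](C)OCc3ccc(OC)cc3 | intermediate
20 | (1S,5R,6S)-6-(PMBO-methyl)-5-[(2S)-2-(PMBO)propyl]-1-methyl-4-(propan-2-yl)cyclohept-3-en-1-ol | CC(C)C1=CC[C@](C)(O)C[C@H](COCc2ccc(OC)cc2)[C@H]1C[C@H](C)OCc3ccc(OC)cc3 | intermediate
21 | alkylborane from 20 (boron on C3, drawn as RBH2 with the hydroxyl written free; configuration as in 22) | CC(C)[C@@H]1[C@H](C[C@H](C)OCc2ccc(OC)cc2)[C@@H](COCc3ccc(OC)cc3)C[C@@](C)(O)C[C@H]1B | intermediate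
22 | (1R,3R,4R,5R,6S)-6-(PMBO-methyl)-5-[(2S)-2-(PMBO)propyl]-1-methyl-4-(propan-2-yl)cycloheptane-1,3-diol | CC(C)[C@@H]1[C@H](C[C@H](C)OCc2ccc(OC)cc2)[C@@H](COCc3ccc(OC)cc3)C[C@@](C)(O)C[C@H]1O | intermediate
23 | (2R,3R,4S,6R)-6-hydroxy-4-(PMBO-methyl)-3-[(2S)-2-(PMBO)propyl]-6-methyl-2-(propan-2-yl)cycloheptan-1-one | CC(C)[C@@H]1[C@H](C[C@H](C)OCc2ccc(OC)cc2)[C@@H](COCc3ccc(OC)cc3)C[C@@](C)(O)CC1=O | intermediate
24 | (2S,3R,4S,6R)-6-hydroxy-4-(PMBO-methyl)-3-[(2S)-2-(PMBO)propyl]-6-methyl-2-(propan-2-yl)cycloheptan-1-one | CC(C)[C@H]1[C@H](C[C@H](C)OCc2ccc(OC)cc2)[C@@H](COCc3ccc(OC)cc3)C[C@@](C)(O)CC1=O | intermediate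
25 | (1R,3S,4S,5R,6S)-6-(PMBO-methyl)-5-[(2S)-2-(PMBO)propyl]-1-methyl-4-(propan-2-yl)cycloheptane-1,3-diol | CC(C)[C@H]1[C@H](C[C@H](C)OCc2ccc(OC)cc2)[C@@H](COCc3ccc(OC)cc3)C[C@@](C)(O)C[C@@H]1O | intermediate
26 | 4-(TBSO)benzoic acid | OC(=O)c1ccc(O[Si](C)(C)C(C)(C)C)cc1 | starting material
27 | (1S,2S,3R,4S,6R)-6-hydroxy-4-(PMBO-methyl)-3-[(2S)-2-(PMBO)propyl]-6-methyl-2-(propan-2-yl)cycloheptyl 4-(TBSO)benzoate | CC(C)[C@H]1[C@H](C[C@H](C)OCc2ccc(OC)cc2)[C@@H](COCc3ccc(OC)cc3)C[C@@](C)(O)C[C@@H]1OC(=O)c1ccc(O[Si](C)(C)C(C)(C)C)cc1 | intermediate
28 | (1S,2S,3R,4S,6R)-4-(PMBO-methyl)-3-[(2S)-2-(PMBO)propyl]-6-methyl-2-(propan-2-yl)-6-(TESO)cycloheptyl 4-(TBSO)benzoate | CC(C)[C@H]1[C@H](C[C@H](C)OCc2ccc(OC)cc2)[C@@H](COCc3ccc(OC)cc3)C[C@@](C)(O[Si](CC)(CC)CC)C[C@@H]1OC(=O)c1ccc(O[Si](C)(C)C(C)(C)C)cc1 | intermediate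
29 | (1S,2S,3R,4S,6R)-4-(hydroxymethyl)-3-[(2S)-2-hydroxypropyl]-6-methyl-2-(propan-2-yl)-6-(TESO)cycloheptyl 4-(TBSO)benzoate | CC(C)[C@H]1[C@H](C[C@H](C)O)[C@@H](CO)C[C@@](C)(O[Si](CC)(CC)CC)C[C@@H]1OC(=O)c1ccc(O[Si](C)(C)C(C)(C)C)cc1 | intermediate
30 | (1S,2S,3S,4S,6R)-4-formyl-6-methyl-3-(2-oxopropyl)-2-(propan-2-yl)-6-(TESO)cycloheptyl 4-(TBSO)benzoate | CC(C)[C@H]1[C@H](CC(C)=O)[C@@H](C=O)C[C@@](C)(O[Si](CC)(CC)CC)C[C@@H]1OC(=O)c1ccc(O[Si](C)(C)C(C)(C)C)cc1 | intermediate
31 | (1S,2S,3R,4R,6R)-4-ethenyl-6-methyl-3-(2-methylprop-2-en-1-yl)-2-(propan-2-yl)-6-(TESO)cycloheptyl 4-(TBSO)benzoate | CC(C)[C@H]1[C@H](CC(C)=C)[C@@H](C=C)C[C@@](C)(O[Si](CC)(CC)CC)C[C@@H]1OC(=O)c1ccc(O[Si](C)(C)C(C)(C)C)cc1 | intermediate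
32 | (3aS,5R,7S,8S,8aR)-2,5-dimethyl-8-(propan-2-yl)-5-(TESO)-1,3a,4,5,6,7,8,8a-octahydroazulen-7-yl 4-(TBSO)benzoate | CC(C)[C@H]1[C@@H]2CC(C)=C[C@H]2C[C@@](C)(O[Si](CC)(CC)CC)C[C@@H]1OC(=O)c1ccc(O[Si](C)(C)C(C)(C)C)cc1 | intermediate
33 | (3aS,5R,7S,8S,8aR)-5-hydroxy-2,5-dimethyl-8-(propan-2-yl)-1,3a,4,5,6,7,8,8a-octahydroazulen-7-yl 4-hydroxybenzoate | CC(C)[C@H]1[C@@H]2CC(C)=C[C@H]2C[C@@](C)(O)C[C@@H]1OC(=O)c1ccc(O)cc1 | intermediate
34 | (2R,3S,3aS,5R,7S,8S,8aR)-2,3-epoxy-5-hydroxy-2,5-dimethyl-8-(propan-2-yl)decahydroazulen-7-yl 4-hydroxybenzoate | CC(C)[C@H]1[C@@H]2C[C@@]3(C)O[C@H]3[C@H]2C[C@@](C)(O)C[C@@H]1OC(=O)c1ccc(O)cc1 | target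

## Step count and least certain steps

Total: 20 steps. Longest linear sequence: 17 steps (steps 1 to 4 and 8 to 20); the three-step branch (steps 5 to 7) joins at step 8.

Step 9 (key step). The most likely failure is heterolytic opening of the cyclopropanolate to a homoenolate–allyl anion pair, which competes because the inward CH2OPMB group raises the barrier of the boat transition state; reclosure would then erode the stereospecificity or give ring-opened ketone on protonation. Fallback: the route sets out from 16, which is silylated (Me3SiCl, imidazole) to the cyclopropyl trimethylsilyl ether F1. F1 is rearranged without base in toluene at 80 to 110 °C to the silyl enol ether F2, and F2 is cleaved with Bu4NF/AcOH at −78 °C. The route is rejoined at 19.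

Step 8. The most likely failure is incomplete enantiocontrol by the chiral titanium alkoxide, possibly with some conjugate addition to the Z enoate. Fallback: from 9 and 14 the reaction is run with achiral catalytic Ti(OiPr)4, which is expected to give 16 together with an equal amount of its (1R,2R)-cyclopropane diastereomer F3. The mixture is taken through step 9, where F3 gives the diastereomeric ketone F4. F4 differs from 19 at two ring centres, one of them 1,3 to the fixed (S) carbinol centre, and is removed by chromatography; the route is rejoined at 19 at the cost of half the material.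

Step 10. The most likely failure is poor facial selectivity of the methyl addition, if the ring populates a conformer with both arms equatorial and the carbonyl faces become similar.

Step 12. The most likely failure is retro-aldol cleavage or dehydration of the β-hydroxy ketone during base-mediated equilibration, or incomplete epimerisation. Fallback: from 20 the ring alkene is epoxidised (mCPBA, attack anti to the C5 arm and syn to the homoallylic hydroxyl) to the 3β,4β-epoxide F5. F5 is treated with BF3·OEt2 at −78 °C in a Meinwald rearrangement: the 1,2-hydride shift from C3 to C4 occurs anti to the departing oxygen and so places the isopropyl group directly in the required orientation without base. The route is rejoined at 24.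

Step 20. The most likely failure is attack of the peracid on the α face, since no directing group secures the face, with acid-induced opening of the oxirane as a lesser concern. Fallback: from 32 the alkene is converted with N-bromosuccinimide in aqueous THF to the bromohydrin F6 (bromonium ion on the α face, water at the tertiary C2 from the β face). Bu4NF then closes the oxirane by internal displacement with inversion at C3 and removes both silyl groups, so the face complementary to direct epoxidation is reached. The route is rejoined at 34.

## Further compounds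

F1 | step 9 | trimethylsilyl ether of 16 (configuration as in 16) | CC(C)/C(=C\C[C@H](C)OCc1ccc(OC)cc1)[C@@H]2C[C@]2(O[Si](C)(C)C)/C=C\COCc3ccc(OC)cc3
F2 | step 9 | trimethylsilyl C1=C7 enol ether of 19 | CC(C)C1=CCC(O[Si](C)(C)C)=C[C@H](COCc2ccc(OC)cc2)[C@H]1C[C@H](C)OCc3ccc(OC)cc3
F3 | step 8 | (1R,2R)-cyclopropane diastereomer of 16 | CC(C)/C(=C\C[C@H](C)OCc1ccc(OC)cc1)[C@H]2C[C@@]2(O)/C=C\COCc3ccc(OC)cc3
F4 | step 8 | (5S,6R)-ring diastereomer of 19 | CC(C)C1=CCC(=O)C[C@@H](COCc2ccc(OC)cc2)[C@@H]1C[C@H](C)OCc3ccc(OC)cc3
F5 | step 12 | 3β,4β-epoxide of 20 (oxirane syn to the C1 hydroxyl) | CC(C)[C@@]12O[C@@H]1C[C@](C)(O)C[C@H](COCc3ccc(OC)cc3)[C@H]2C[C@H](C)OCc4ccc(OC)cc4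
F6 | step 20 | bromohydrin of 32 (2β-hydroxy, 3α-bromo) | CC(C)[C@H]1[C@@H]2C[C@@](C)(O)[C@H](Br)[C@H]2C[C@@](C)(O[Si](CC)(CC)CC)C[C@@H]1OC(=O)c1ccc(O[Si](C)(C)C(C)(C)C)cc1
A1 | alternative 1 | trans keto-aldehyde: 4-formyl-6-methyl-3-(2-oxopropyl)-2-(propan-2-yl)cycloheptane-1,6-diol bis(TES) ether, configured as in 30 | CC(C)[C@H]1[C@H](CC(C)=O)[C@@H](C=O)C[C@@](C)(O[Si](CC)(CC)CC)C[C@@H]1O[Si](CC)(CC)CC
A2 | alternative 1 | (3aS,5R,7S,8S,8aR)-2,5-dimethyl-8-(propan-2-yl)-1,3a,4,5,6,7,8,8a-octahydroazulene-5,7-diol bis(TES) ether | CC(C)[C@H]1[C@@H]2CC(C)=C[C@H]2C[C@@](C)(O[Si](CC)(CC)CC)C[C@@H]1O[Si](CC)(CC)CC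
A3 | alternative 2 | cyclopent-2-en-1-one | O=C1C=CCC1
A4 | alternative 2 | 1-methoxy-3-methyl-1-(trimethylsilyloxy)but-1-ene | COC(=CC(C)C)O[Si](C)(C)C
A5 | alternative 2 | 3-iodo-2-methylprop-1-ene | CC(=C)CI
A6 | alternative 2 | methyl 3-methyl-2-[trans-2-(2-methylprop-2-en-1-yl)-3-oxocyclopentyl]butanoate | CC(C)[C@H](C(=O)OC)[C@@H]1CCC(=O)[C@H]1CC(C)=C
A7 | alternative 3 | 6-methyl-3-(propan-2-yl)non-1-en-8-yne-4,6-diol bis(TES) ether (anti diol, configured as in the target) | CC(C)[C@@H](C=C)[C@@H](O[Si](CC)(CC)CC)C[C@](C)(O[Si](CC)(CC)CC)CC#C
A8 | alternative 3 | 5,7-dihydroxy-5-methyl-8-(propan-2-yl)-4,5,6,7,8,8a-hexahydroazulen-2(1H)-one bis(TES) ether | CC(C)[C@H]1[C@@H]2CC(=O)C=C2C[C@@](C)(O[Si](CC)(CC)CC)C[C@@H]1O[Si](CC)(CC)CC
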